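**Plan**

1. Retrosynthetic cuts, in order: the acetyl C–O bond at C12, then the four C–O bonds of the two oxiranes (O–C2, O–C3, O–C6, O–C7) in one operation, then C12–C13 (allylboration), the C12–O bond (allylic oxidation of a farnesyl methyl), and finally C3–CH3 and C4–C5 (acetoacetate homologation of nerol).
2. Forward, the open chain is joined first (nerol C5–C11, acetoacetate C1–C4, one methyl), C12 is oxidised to the enal, and the C13–C15 isopropylallyl unit (isovaleraldehyde plus formaldehyde) is added; both oxirane rings then arise together in one flask and the acetate is removed last.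
3. Enabling feature: both oxiranes lie on trisubstituted alkenes with one vinylic hydrogen each (H–C2 of the 2E alkene, H–C6 of the 6Z alkene). Both need oxygen on the same face relative to that hydrogen (R at C2 and at C6), so one enantiomer of a chiral dioxirane can close the C2–C3 ring and the C6–C7 ring.
4. Stereochemistry: 6Z comes from nerol, 2E from the Z-enol phosphate/cuprate pair, 10E from the SeO2 oxidation, 12R from an allylborane built on (−)-α-pinene, and 2R,3R,6R,7S from the D-fructose-derived ketone acting on the fixed alkene geometries.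
5. Site control in the ring-forming step: C10=C11 is switched off by the C12 acetate, C14=CH2 is 1,1-disubstituted, and C1–OH stays free.

Key step: step 15

Remark on the chemistry (assumption): the target SMILES is read as (2R,3R,6R,7S,10E,12R). Locants follow the C16 chain, with C1 the CH2OH carbon, C12 the secondary carbinol, C14 the methylidene-bearing carbon and C15 the isopropyl methine. Ipc is isopinocampheyl, and (+)-Ipc2BOMe is the methoxyborane made from (−)-α-pinene. The fructose-derived ketone is 1,2:4,5-di-O-isopropylidene-β-D-erythro-2,3-hexodiulo-2,6-pyranose, CC1(C)OC[C@@]2(O1)OC[C@H]3OC(C)(C)O[C@H]3C2=O.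

**Route**

Step 1
Reactants: 1 nerol, (2Z)-3,7-dimethylocta-2,6-dien-1-ol
Product: 2 neryl bromide, (2Z)-1-bromo-3,7-dimethylocta-2,6-diene
Conditions: PBr3 (0.4 equiv), Et2O, −10 °C → 0 °C; used crude
Reagents that add atoms: phosphorus tribromide, BrP(Br)Br
Why: Bromination of a primary allylic alcohol with PBr3 (SN2 on the bromophosphite) at low temperature should give the primary bromide with the Z geometry of nerol intact and little allylic transposition.

Step 2
Reactants: 3 ethyl acetoacetate; 2 neryl bromide
Product: 5 ethyl (6Z)-7,11-dimethyl-3-oxododeca-6,10-dienoate, via acetoacetate dianion 4 (not isolated)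
Conditions: 3, NaH, THF, 0 °C; n-BuLi, 0 °C; then 2, 0 °C → rt; aq. NH4Cl
Reagents that add atoms: none
Why: Weiler acetoacetate dianion alkylation: the more nucleophilic terminal carbanion should displace the primary allylic bromide by SN2 and so form C4–C5 without touching the Z alkene.

Step 3
Reactants: 5 ethyl (6Z)-7,11-dimethyl-3-oxododeca-6,10-dienoate
Product: 7 ethyl (2Z,6Z)-3-[(diethoxyphosphoryl)oxy]-7,11-dimethyldodeca-2,6,10-trienoate, via sodium enolate 6 (not isolated)
Conditions: NaH, Et2O, 0 °C; ClP(O)(OEt)2, 0 °C → rt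
Reagents that add atoms: diethyl chlorophosphate, CCOP(=O)(Cl)OCC
Why: O-Phosphorylation of the sodium-chelated enolate of a β-keto ester in ether (enol phosphate formation) should give the Z enol phosphate, because sodium holds the enolate oxygen and the ester carbonyl on the same side.

Step 4
Reactants: 7 ethyl (2Z,6Z)-3-[(diethoxyphosphoryl)oxy]-7,11-dimethyldodeca-2,6,10-trienoate
Product: 8 ethyl (2E,6Z)-3,7,11-trimethyldodeca-2,6,10-trienoate (ethyl (2E,6Z)-farnesoate)
Conditions: Me2CuLi (from MeLi and CuI), Et2O, −78 °C → −45 °C; aq. NH4Cl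
Reagents that add atoms: lithium dimethylcuprate Me2CuLi, [Li+].C[Cu-]C
Why: Cuprate coupling of the enol phosphate of a β-keto ester (addition–elimination with retention of geometry) should replace the phosphate by methyl and turn the Z phosphate into the 2E trisubstituted enoate, the low temperature preventing conjugate addition to the product.

Step 5
Reactants: 8 ethyl (2E,6Z)-3,7,11-trimethyldodeca-2,6,10-trienoate
Product: 9 (2E,6Z)-3,7,11-trimethyldodeca-2,6,10-trien-1-ol ((2E,6Z)-farnesol)
Conditions: i-Bu2AlH (2.5 equiv), CH2Cl2, −78 °C → 0 °C; aq. KNaC4H4O6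
Reagents that add atoms: none
Why: Reduction with i-Bu2AlH delivers hydride 1,2 to the α,β-unsaturated ester, giving the allylic alcohol and leaving the isolated alkenes and their geometries alone.

Step 6
Reactants: 9 (2E,6Z)-3,7,11-trimethyldodeca-2,6,10-trien-1-ol
Product: 10 tert-butyldimethyl{[(2E,6Z)-3,7,11-trimethyldodeca-2,6,10-trien-1-yl]oxy}silane
Conditions: TBSCl, imidazole, CH2Cl2, 0 °C → rt
Reagents that add atoms: tert-butyldimethylsilyl chloride, CC(C)(C)[Si](C)(C)Cl
Why: Silylation of a primary alcohol with TBSCl and imidazole is routine and gives an ether that should survive allylic oxidation, allylboration with alkaline peroxide work-up and acetylation, yet can be removed beside an acetate.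

Step 7
Reactants: 10 tert-butyldimethyl{[(2E,6Z)-3,7,11-trimethyldodeca-2,6,10-trien-1-yl]oxy}silane
Product: 11 (2E,6Z,10E)-12-[(tert-butyldimethylsilyl)oxy]-2,6,10-trimethyldodeca-2,6,10-trien-1-ol
Conditions: SeO2 (0.2 equiv), t-BuOOH (70% aq., 3 equiv), salicylic acid (0.1 equiv), CH2Cl2, 0 °C → rt; stopped at partial conversion, 10 recycled
Reagents that add atoms: selenium dioxide, O=[Se]=O; tert-butyl hydroperoxide, CC(C)(C)OO
Why: Sharpless catalytic SeO2/t-BuOOH allylic oxidation (ene reaction then [2,3]-sigmatropic shift) should hydroxylate the E methyl of the terminal, most electron-rich trisubstituted alkene and fix the 10E geometry, C2=C3 being deactivated by its allylic silyl ether; any enal formed by over-oxidation is combined with the product of step 8.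

Step 8
Reactants: 11 (2E,6Z,10E)-12-[(tert-butyldimethylsilyl)oxy]-2,6,10-trimethyldodeca-2,6,10-trien-1-ol
Product: 12 (2E,6Z,10E)-12-[(tert-butyldimethylsilyl)oxy]-2,6,10-trimethyldodeca-2,6,10-trienal
Conditions: MnO2 (activated, excess), CH2Cl2, rt
Reagents that add atoms: none
Why: MnO2 oxidation is selective for allylic alcohols and should give the E enal without isomerisation or attack on the silyl ether.

Step 9
Reactants: 13 isovaleraldehyde (3-methylbutanal)
Product: 14 3-methyl-2-methylidenebutanal (2-isopropylacrolein)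
Conditions: aq. HCHO (37%), pyrrolidine (10 mol %), EtCO2H (10 mol %), i-PrOH, 45 °C
Reagents that add atoms: formaldehyde, C=O
Why: Amine-catalysed Mannich condensation with formaldehyde followed by elimination (α-methylenation of an aldehyde) should install the methylidene group that becomes C14=CH2.

Step 10
Reactants: 14 3-methyl-2-methylidenebutanal
Product: 15 3-methyl-2-methylidenebutan-1-ol
Conditions: NaBH4, CeCl3·7H2O, MeOH, 0 °C
Reagents that add atoms: none
Why: Luche reduction should deliver hydride 1,2 to the enal and avoid conjugate reduction.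

Step 11
Reactants: 15 3-methyl-2-methylidenebutan-1-ol
Product: 16 2-(bromomethyl)-3-methylbut-1-ene
Conditions: PBr3 (0.4 equiv), Et2O, 0 °C
Reagents that add atoms: phosphorus tribromide, BrP(Br)Br
Why: PBr3 converts the primary allylic alcohol into the bromide, and because the two allyl termini of this 2-substituted allyl system are identical, SN2 and SN2′ pathways give the same product.

Step 12
Reactants: 12 (2E,6Z,10E)-12-[(tert-butyldimethylsilyl)oxy]-2,6,10-trimethyldodeca-2,6,10-trienal; 16 2-(bromomethyl)-3-methylbut-1-ene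
Product: 20 (5R,6E,10Z,14E)-16-[(tert-butyldimethylsilyl)oxy]-2,6,10,14-tetramethyl-3-methylidenehexadeca-6,10,14-trien-5-ol, via 2-isopropylallylmagnesium bromide 17 (not isolated), via B-(2-isopropylallyl)diisopinocampheylborane 18 (not isolated), via diisopinocampheylborinate adduct 19 (not isolated)
Conditions: 16, Mg, Et2O, 0 °C; (+)-Ipc2BOMe, Et2O, −78 °C → rt; 12, −78 °C; NaOH, H2O2, rt
Reagents that add atoms: none
Why: Brown asymmetric allylboration: the allyl Grignard reagent is transmetalated to boron and the B-allyl borane adds 1,2 to the enal through a closed chair six-membered transition state, in which the isopinocampheyl groups from (−)-α-pinene should direct the 2-isopropylallyl group to the aldehyde face that gives 12R (the (+)-α-pinene series being the one that leads to S carbinols when the aldehyde residue outranks the allyl carbon).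

Step 13
Reactants: 20 (5R,6E,10Z,14E)-16-[(tert-butyldimethylsilyl)oxy]-2,6,10,14-tetramethyl-3-methylidenehexadeca-6,10,14-trien-5-ol
Product: 21 (5R,6E,10Z,14E)-16-[(tert-butyldimethylsilyl)oxy]-2,6,10,14-tetramethyl-3-methylidenehexadeca-6,10,14-trien-5-yl acetate
Conditions: Ac2O, Et3N, DMAP (cat.), CH2Cl2, 0 °C → rt
Reagents that add atoms: acetic anhydride, CC(=O)OC(C)=O
Why: DMAP-catalysed acylation of the secondary allylic alcohol does not break the C12–O bond, so 12R is retained, and it installs the ester that later deactivates C10=C11.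

Step 14
Reactants: 21 (5R,6E,10Z,14E)-16-[(tert-butyldimethylsilyl)oxy]-2,6,10,14-tetramethyl-3-methylidenehexadeca-6,10,14-trien-5-yl acetate
Product: 22 (2E,6Z,10E,12R)-1-hydroxy-3,7,11,15-tetramethyl-14-methylidenehexadeca-2,6,10-trien-12-yl acetate
Conditions: HF·pyridine, pyridine, THF, 0 °C → rt
Reagents that add atoms: none
Why: Fluoride-driven cleavage of the Si–O bond with pyridine-buffered HF·pyridine should free the primary allylic alcohol while the secondary acetate and the four alkenes stay untouched.

Step 15
Reactants: 22 (2E,6Z,10E,12R)-1-hydroxy-3,7,11,15-tetramethyl-14-methylidenehexadeca-2,6,10-trien-12-yl acetate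
Product: 23 (2R,3R,6R,7S,10E,12R)-2,3:6,7-diepoxy-1-hydroxy-3,7,11,15-tetramethyl-14-methylidenehexadec-10-en-12-yl acetate
Conditions: D-fructose-derived ketone (0.6 equiv), Oxone (2KHSO5·KHSO4·K2SO4, about 1.4 equiv per alkene, slow addition), K2CO3, Bu4NHSO4 (cat.), Na2B4O7/Na2EDTA buffer (pH 10.5), MeCN–CH2(OMe)2–H2O, 0 °C
Reagents that add atoms: potassium peroxymonosulfate KHSO5 (active salt of Oxone), [K+].[O-]S(=O)(=O)OO
Why: KHSO5 turns the fructose-derived ketone into a chiral dioxirane that hands one oxygen to each alkene in a concerted spiro transition state and regenerates the ketone; this is the Shi asymmetric epoxidation, known for trisubstituted alkenes, for allylic alcohols and for polyenes oxidised at several sites in one pot. Each oxirane (C2–O–C3 and C6–O–C7) closes by this single-step [2+1] oxygen-atom transfer, both C–O bonds of a ring forming on one alkene face, so the 2E alkene gives the trans-disposed 2,3-oxide and the 6Z alkene the cis-disposed 6,7-oxide. The face is chosen by the catalyst: the lone vinylic hydrogen (H–C2, H–C6) takes the crowded position next to the spiro ketal, which for the D-fructose ketone (the enantiomer that gives R,R oxides from trans alkenes) makes both CH carbons R, and the fixed geometries then make C3 R and C7 S; the remote C12 centre takes no part. Site selectivity among four alkenes rests on electronics and substitution: C6=C7 is an isolated trisubstituted alkene and C2=C3 carries only a free allylic hydroxyl, whereas C10=C11 is deactivated by the allylic C12 acetate and C14=CH2 is 1,1-disubstituted and slow towards this dioxirane. Oxone is metered at pH 10.5 and the addition is stopped once the mono-epoxides are consumed, which should keep over-oxidation and Baeyer–Villiger loss of the catalyst low. A facial error at either site would appear as a diastereomer of 23 and should be removable by chromatography.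

Step 16
Reactants: 23 (2R,3R,6R,7S,10E,12R)-2,3:6,7-diepoxy-1-hydroxy-3,7,11,15-tetramethyl-14-methylidenehexadec-10-en-12-yl acetate
Product: 24 (2R,3R,6R,7S,10E,12R)-2,3:6,7-diepoxy-3,7,11,15-tetramethyl-14-methylidenehexadec-10-ene-1,12-diol (target)
Conditions: K2CO3, MeOH, 0 °C → rt
Reagents that add atoms: none
Why: Base-catalysed transesterification with methanol should remove the acetate without breaking the C12–O bond, so 12R is kept, and at this temperature the trisubstituted oxiranes should not be opened nor the 2,3-epoxy alcohol driven to its less stable Payne isomer.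

**Compound list**

1 | nerol, (2Z)-3,7-dimethylocta-2,6-dien-1-ol | CC(C)=CCC/C(C)=C\CO | starting material
2 | neryl bromide, (2Z)-1-bromo-3,7-dimethylocta-2,6-diene | CC(C)=CCC/C(C)=C\CBr | intermediate
3 | ethyl acetoacetate | CCOC(=O)CC(C)=O | starting material
4 | acetoacetate dianion (sodium lithium dienolate of 3, formed in the flask) | [Li+].[Na+].C=C([O-])C=C([O-])OCC | intermediate
5 | ethyl (6Z)-7,11-dimethyl-3-oxododeca-6,10-dienoate | CC(C)=CCC/C(C)=C\CCC(=O)CC(=O)OCC | intermediate
6 | sodium (Z)-enolate of 5 (formed in the flask) | [Na+].CC(C)=CCC/C(C)=C\CC/C([O-])=C/C(=O)OCC | intermediate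
7 | ethyl (2Z,6Z)-3-[(diethoxyphosphoryl)oxy]-7,11-dimethyldodeca-2,6,10-trienoate | CC(C)=CCC/C(C)=C\CC/C(OP(=O)(OCC)OCC)=C/C(=O)OCC | intermediate
8 | ethyl (2E,6Z)-3,7,11-trimethyldodeca-2,6,10-trienoate | CC(C)=CCC/C(C)=C\CC/C(C)=C/C(=O)OCC | intermediate
9 | (2E,6Z)-3,7,11-trimethyldodeca-2,6,10-trien-1-ol | CC(C)=CCC/C(C)=C\CC/C(C)=C/CO | intermediate
10 | tert-butyldimethyl{[(2E,6Z)-3,7,11-trimethyldodeca-2,6,10-trien-1-yl]oxy}silane | CC(C)=CCC/C(C)=C\CC/C(C)=C/CO[Si](C)(C)C(C)(C)C | intermediate
11 | (2E,6Z,10E)-12-[(tert-butyldimethylsilyl)oxy]-2,6,10-trimethyldodeca-2,6,10-trien-1-ol | OC/C(C)=C/CC/C(C)=C\CC/C(C)=C/CO[Si](C)(C)C(C)(C)C | intermediate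
12 | (2E,6Z,10E)-12-[(tert-butyldimethylsilyl)oxy]-2,6,10-trimethyldodeca-2,6,10-trienal | O=C/C(C)=C/CC/C(C)=C\CC/C(C)=C/CO[Si](C)(C)C(C)(C)C | intermediate
13 | isovaleraldehyde (3-methylbutanal) | CC(C)CC=O | starting material
14 | 3-methyl-2-methylidenebutanal | C=C(C=O)C(C)C | intermediate
15 | 3-methyl-2-methylidenebutan-1-ol | C=C(CO)C(C)C | intermediate
16 | 2-(bromomethyl)-3-methylbut-1-ene | C=C(CBr)C(C)C | intermediate
17 | 2-isopropylallylmagnesium bromide (formed in the flask) | C=C(C[Mg]Br)C(C)C | intermediate
18 | B-(2-isopropylallyl)diisopinocampheylborane, Ipc groups from (−)-α-pinene (formed in the flask) | C=C(CB([C@H]1C[C@H]2C[C@@H]([C@@H]1C)C2(C)C)[C@H]1C[C@H]2C[C@@H]([C@@H]1C)C2(C)C)C(C)C | intermediate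
19 | diisopinocampheylborinate adduct, the O-boryl derivative of 20 (formed in the flask) | C=C(C[C@@H](OB([C@H]1C[C@H]2C[C@@H]([C@@H]1C)C2(C)C)[C@H]1C[C@H]2C[C@@H]([C@@H]1C)C2(C)C)/C(C)=C/CC/C(C)=C\CC/C(C)=C/CO[Si](C)(C)C(C)(C)C)C(C)C | intermediate
20 | (5R,6E,10Z,14E)-16-[(tert-butyldimethylsilyl)oxy]-2,6,10,14-tetramethyl-3-methylidenehexadeca-6,10,14-trien-5-ol | C=C(C[C@@H](O)/C(C)=C/CC/C(C)=C\CC/C(C)=C/CO[Si](C)(C)C(C)(C)C)C(C)C | intermediate
21 | (5R,6E,10Z,14E)-16-[(tert-butyldimethylsilyl)oxy]-2,6,10,14-tetramethyl-3-methylidenehexadeca-6,10,14-trien-5-yl acetate | C=C(C[C@@H](OC(C)=O)/C(C)=C/CC/C(C)=C\CC/C(C)=C/CO[Si](C)(C)C(C)(C)C)C(C)C | intermediate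
22 | (2E,6Z,10E,12R)-1-hydroxy-3,7,11,15-tetramethyl-14-methylidenehexadeca-2,6,10-trien-12-yl acetate | C=C(C[C@@H](OC(C)=O)/C(C)=C/CC/C(C)=C\CC/C(C)=C/CO)C(C)C | intermediate
23 | (2R,3R,6R,7S,10E,12R)-2,3:6,7-diepoxy-1-hydroxy-3,7,11,15-tetramethyl-14-methylidenehexadec-10-en-12-yl acetate | C=C(C[C@@H](OC(C)=O)/C(C)=C/CC[C@]1(C)O[C@@H]1CC[C@@]1(C)O[C@@H]1CO)C(C)C | intermediate
24 | (2R,3R,6R,7S,10E,12R)-2,3:6,7-diepoxy-3,7,11,15-tetramethyl-14-methylidenehexadec-10-ene-1,12-diol | C=C(C[C@@H](O)/C(C)=C/CC[C@]1(C)O[C@@H]1CC[C@@]1(C)O[C@@H]1CO)C(C)C | target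

**Step count and risks**

Total step count: 16. Longest linear sequence: 13 steps (steps 1–8 and 12–16, from nerol); steps 9–11 build the allyl bromide in a three-step side branch.

Steps most likely to fail:

1. Step 15. Oxygen transfer to C2=C3, slowed by its allylic hydroxyl, may lag so far behind C6=C7 that forcing it to completion starts oxidation at C10=C11 or at the methylidene group, or its facial selectivity may fall short. The fallback sets out from 22. A Sharpless asymmetric epoxidation (Ti(OiPr)4, D-(−)-diethyl tartrate, t-BuOOH, 4 Å molecular sieves, CH2Cl2, −20 °C) uses the C1 hydroxyl to direct oxygen to C2=C3 alone and to set 2R,3R, giving (2R,3R,6Z,10E,12R)-2,3-epoxy-1-hydroxy-3,7,11,15-tetramethyl-14-methylidenehexadeca-6,10-dien-12-yl acetate F1. A single-site epoxidation of the remaining isolated trisubstituted alkene C6=C7 with the same fructose-derived ketone and Oxone then comes back to the route at 23.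

2. Step 12. The allyl reagent may be lost to Wurtz coupling while the Grignard reagent forms, or the enantioselectivity of the allyl transfer may erode because of the 2-isopropyl substituent, the magnesium salts or poor temperature control. The fallback sets out from 12 and 16. A Barbier addition (Zn, THF/aq. NH4Cl, rt) gives racemic (5RS,6E,10Z,14E)-16-[(tert-butyldimethylsilyl)oxy]-2,6,10,14-tetramethyl-3-methylidenehexadeca-6,10,14-trien-5-ol F2. Oxidation with Dess–Martin periodinane buffered by NaHCO3 gives (6E,10Z,14E)-16-[(tert-butyldimethylsilyl)oxy]-2,6,10,14-tetramethyl-3-methylidenehexadeca-6,10,14-trien-5-one F3, kept neutral so the methylidene group does not move into conjugation. Corey–Bakshi–Shibata reduction with the (S)-Me-CBS oxazaborolidine and catecholborane in toluene at −78 °C, the trisubstituted alkenyl group acting as the large substituent, should then set 12R and come back to the route at 20.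

3. Step 7. Ene oxidation at internal allylic positions (C8 and the methyl on C7) and over-oxidation may compete with attack at the terminal E methyl and cut the throughput. The fallback sets out from 10 and replaces steps 7 and 8. Terminal-selective bromohydrin formation (NBS, THF/H2O, 0 °C) gives racemic (6Z,10E)-3-bromo-12-[(tert-butyldimethylsilyl)oxy]-2,6,10-trimethyldodeca-6,10-dien-2-ol F4. Ring closure with K2CO3 in MeOH gives tert-butyl{[(2E,6Z)-9-(3,3-dimethyloxiran-2-yl)-3,7-dimethylnona-2,6-dien-1-yl]oxy}dimethylsilane F5. Cleavage with H5IO6 in THF/Et2O at 0 °C gives (4Z,8E)-10-[(tert-butyldimethylsilyl)oxy]-4,8-dimethyldeca-4,8-dienal F6. An E-selective Wittig reaction with the stabilised ylide Ph3P=C(CH3)CHO in toluene at 80 °C then comes back to the route at 12.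

**Further compounds**

F1 | step 15 | (2R,3R,6Z,10E,12R)-2,3-epoxy-1-hydroxy-3,7,11,15-tetramethyl-14-methylidenehexadeca-6,10-dien-12-yl acetate | C=C(C[C@@H](OC(C)=O)/C(C)=C/CC/C(C)=C\CC[C@@]1(C)O[C@@H]1CO)C(C)C
F2 | step 12 | (5RS,6E,10Z,14E)-16-[(tert-butyldimethylsilyl)oxy]-2,6,10,14-tetramethyl-3-methylidenehexadeca-6,10,14-trien-5-ol (racemic) | C=C(CC(O)/C(C)=C/CC/C(C)=C\CC/C(C)=C/CO[Si](C)(C)C(C)(C)C)C(C)C
F3 | step 12 | (6E,10Z,14E)-16-[(tert-butyldimethylsilyl)oxy]-2,6,10,14-tetramethyl-3-methylidenehexadeca-6,10,14-trien-5-one | C=C(CC(=O)/C(C)=C/CC/C(C)=C\CC/C(C)=C/CO[Si](C)(C)C(C)(C)C)C(C)C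
F4 | step 7 | (6Z,10E)-3-bromo-12-[(tert-butyldimethylsilyl)oxy]-2,6,10-trimethyldodeca-6,10-dien-2-ol (racemic) | CC(C)(O)C(Br)CC/C(C)=C\CC/C(C)=C/CO[Si](C)(C)C(C)(C)C
F5 | step 7 | tert-butyl{[(2E,6Z)-9-(3,3-dimethyloxiran-2-yl)-3,7-dimethylnona-2,6-dien-1-yl]oxy}dimethylsilane (racemic) | CC1(C)OC1CC/C(C)=C\CC/C(C)=C/CO[Si](C)(C)C(C)(C)C
F6 | step 7 | (4Z,8E)-10-[(tert-butyldimethylsilyl)oxy]-4,8-dimethyldeca-4,8-dienal | O=CCC/C(C)=C\CC/C(C)=C/CO[Si](C)(C)C(C)(C)C
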